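The target is cut at C12–C13 into bicyclic diene 16 and (E)-vinyl iodide 26, which carries the monocyclic ring. The decalin rests on one ring closure: quaternary C10 of ring B lies next to C9, which can be a ketone, so ring A is closed at the C1–C10 bond by intramolecular deconjugative α-alkylation of the dienolate of 2-methyl-3-(5-iodo-2-methylpentan-2-yl)cyclohex-2-enone 8, in which the C4 gem-dimethyl arm sits on C5. One operation closes ring A, sets quaternary C10 under a chiral phase-transfer catalyst and moves the double bond to C5=C6; its hydrogenation gives the trans fusion, and the C9 ketone later becomes the C8=C9 alkene.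

Key step: step 5

Numbering used: decalin C1–C10 (ring A: C1–C5 and C10; ring B: C5–C10; methyl groups on C4, C4, C8 and C10), chain C11–C16 from C9, ring carbon C17 of the monocycle bearing the chain.

Remark: the sense of induction of the chiral ammonium salt (step 5) and of the phosphoramidite (step 13) cannot be predicted with certainty; in each case the catalyst antipode that gives the drawn configuration is meant.

Step 1
Reactants: 1 5-chloropentan-2-one
Product: 2 5-chloro-2-methylpentan-2-ol
Conditions: MeMgBr, Et2O, −20 to 0 °C; H2O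
Reagents that add atoms: methylmagnesium bromide, C[Mg]Br
Why: Grignard 1,2-addition of the methyl nucleophile to the ketone gives the tertiary alcohol, and the low temperature keeps the δ-chloro alkoxide from closing to 2,2-dimethyltetrahydrofuran.

Step 2
Reactants: 2 5-chloro-2-methylpentan-2-ol
Product: 3 2-bromo-5-chloro-2-methylpentane
Conditions: 48% aq. HBr, 0 °C
Reagents that add atoms: hydrogen bromide, Br
Why: SN1 substitution of the tertiary alcohol by bromide through the tertiary cation is fast at 0 °C, whereas the primary chloride is inert to aqueous acid.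

Step 3
Reactants: 3 2-bromo-5-chloro-2-methylpentane, 4 3-ethoxy-2-methylcyclohex-2-en-1-one
Product: 7 3-(5-chloro-2-methylpentan-2-yl)-2-methylcyclohex-2-en-1-one, via tertiary Grignard reagent 5 (not isolated), via carbinol adduct 6 (not isolated)
Conditions: Mg, THF, 0 °C; LaCl3·2LiCl, 4, THF, −40 to 0 °C; 2 M HCl, rt
Reagents that add atoms: water, O
Why: Magnesium inserts into the tertiary C–Br bond far faster than into the primary C–Cl bond, the LaCl3·2LiCl-activated carbonyl of the vinylogous ester takes up the hindered Grignard reagent by 1,2-addition, and aqueous acid hydrolyses the enol ether with allylic transposition to the 3-substituted enone (Stork–Danheiser sequence).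

Step 4
Reactants: 7 3-(5-chloro-2-methylpentan-2-yl)-2-methylcyclohex-2-en-1-one
Product: 8 3-(5-iodo-2-methylpentan-2-yl)-2-methylcyclohex-2-en-1-one
Conditions: NaI, acetone, reflux
Reagents that add atoms: sodium iodide, [Na+].[I-]
Why: Finkelstein exchange of the primary chloride for iodide, driven by precipitation of NaCl, provides the better leaving group for the low-temperature ring closure.

Step 5
Reactants: 8 3-(5-iodo-2-methylpentan-2-yl)-2-methylcyclohex-2-en-1-one
Product: 10 (8aS)-5,5,8a-trimethyl-3,5,6,7,8,8a-hexahydronaphthalen-1(2H)-one, via ammonium dienolate 9 (not isolated)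
Conditions: chiral N-spiro bis(binaphthyl)ammonium bromide with 3,4,5-trifluorophenyl groups at the 3,3'-positions (2 mol%), 50% aq. KOH, toluene, 0 °C
Reagents that add atoms: none
Why: Proposed new method: hydroxide removes a C6 hydrogen of 8 at the interface and the chiral ammonium cation carries the extended dienolate 9 into toluene as a contact ion pair, where its α-carbon C10 displaces the tethered primary iodide at C1 in an intramolecular SN2 reaction. The closest known reaction types are the base-mediated deconjugative α-alkylation of 2-alkylcyclohex-2-enones (4-en-3-ones to 4,4-dialkyl-5-enes) and the phase-transfer-catalysed enantioselective alkylation of α-substituted cyclic ketones to α-quaternary ketones, which have not been combined in an intramolecular alkylation of a dienolate. Ring A closes in the 6-(enolexo)-exo-tet mode through a half-chair in which C1 reaches C10 perpendicular to the dienolate plane. C10 is the only new stereocentre and is controlled by the catalyst: the cation, held at the enolate oxygen, shields one face of the planar dienolate so that the arm folds over the open face, and the low temperature and non-polar solvent should let the ion pair outrun the racemic interfacial reaction. The step needs α- over γ-alkylation (attack at C6 would also give a six-membered ring) and C- over O-alkylation: the α-carbon carries the highest charge density of the dienolate, attack there relieves the strain between the C10 methyl and the tertiary arm on C5, and O-alkylation would need an eight-membered ring.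

Step 6
Reactants: 10 (8aS)-5,5,8a-trimethyl-3,5,6,7,8,8a-hexahydronaphthalen-1(2H)-one
Product: 11 (4aS,8aS)-5,5,8a-trimethyloctahydronaphthalen-1(2H)-one
Conditions: H2 (4 bar), Pd/C, EtOAc, rt
Reagents that add atoms: none
Why: Heterogeneous catalytic hydrogenation should deliver hydrogen to C5 from the face opposite the angular C10 methyl and the axial C4 methyl, which sets C5 and gives the trans-fused decalone, while the hindered ketone is not reduced.

Step 7
Reactants: 11 (4aS,8aS)-5,5,8a-trimethyloctahydronaphthalen-1(2H)-one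
Product: 13 (4aS,8aS)-2,5,5,8a-tetramethyloctahydronaphthalen-1(2H)-one (C2 epimers), via lithium enolate 12 (not isolated)
Conditions: LiN(iPr)2, THF, −78 °C; MeI, −78 to 0 °C
Reagents that add atoms: iodomethane, CI
Why: Enolate alkylation: LiN(iPr)2 can only deprotonate C8 because C10 is quaternary, and methylation there installs the C8 methyl group, whose configuration is of no consequence because C8 becomes trigonal in step 8.

Step 8
Reactants: 13 (4aS,8aS)-2,5,5,8a-tetramethyloctahydronaphthalen-1(2H)-one
Product: 15 (4aS,8aS)-2,5,5,8a-tetramethyl-3,4,4a,5,6,7,8,8a-octahydronaphthalen-1-yl trifluoromethanesulfonate, via potassium enolate 14 (not isolated)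
Conditions: KN(SiMe3)2, THF, −78 to 0 °C; PhNTf2
Reagents that add atoms: N-phenylbis(trifluoromethanesulfonimide), O=S(=O)(N(c1ccccc1)S(=O)(=O)C(F)(F)F)C(F)(F)F
Why: Regiospecific enolisation toward C8, the only enolisable position, and O-sulfonylation of the enolate fix the C8=C9 double bond as the fully substituted enol triflate.

Step 9
Reactants: 15 (4aS,8aS)-2,5,5,8a-tetramethyl-3,4,4a,5,6,7,8,8a-octahydronaphthalen-1-yl trifluoromethanesulfonate
Product: 16 (4aS,8aS)-1-ethenyl-2,5,5,8a-tetramethyl-3,4,4a,5,6,7,8,8a-octahydronaphthalene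
Conditions: vinylboronic acid pinacol ester, PdCl2(dppf), K2CO3, dioxane/H2O, 80 °C
Reagents that add atoms: vinylboronic acid pinacol ester, C=CB1OC(C)(C)C(C)(C)O1
Why: Suzuki–Miyaura coupling of the enol triflate with the small vinylboronate should overcome the hindrance at C9 and installs C11 and C12 with the C8=C9 alkene in place.

Step 10
Reactants: 17 2,2-dimethylcyclohexan-1-one
Product: 18 2,2-dimethyl-6-methylidenecyclohexan-1-one
Conditions: (CH2O)n, N-methylanilinium trifluoroacetate, THF, reflux
Reagents that add atoms: paraformaldehyde (as formaldehyde), C=O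
Why: Mannich-type α-methylenation through the anilinium-derived iminium ion can only occur at C6 because C2 is quaternary.

Step 11
Reactants: 18 2,2-dimethyl-6-methylidenecyclohexan-1-one
Product: 19 2,2-dimethyl-6-methylidenecyclohexan-1-ol (racemic)
Conditions: NaBH4, CeCl3·7H2O, MeOH, 0 °C
Reagents that add atoms: none
Why: Luche reduction gives clean 1,2-reduction of the α-methylene ketone to the allylic alcohol, whose carbinol configuration is lost in step 12.

Step 12
Reactants: 19 2,2-dimethyl-6-methylidenecyclohexan-1-ol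
Product: 20 1-(chloromethyl)-3,3-dimethylcyclohex-1-ene
Conditions: SOCl2, Et2O, 0 °C to rt
Reagents that add atoms: thionyl chloride, O=S(Cl)Cl
Why: The chlorosulfite should collapse by SNi' with allylic transposition, because direct substitution at the neopentyl-type secondary carbon is slow, to give the primary allylic chloride with the trisubstituted ring alkene.

Step 13
Reactants: 20 1-(chloromethyl)-3,3-dimethylcyclohex-1-ene, 21 (4-bromobut-1-yn-1-yl)trimethylsilane
Product: 23 {4-[(1S)-2,2-dimethyl-6-methylidenecyclohexyl]but-1-yn-1-yl}trimethylsilane, via alkynyl Grignard reagent 22 (not isolated)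
Conditions: 21, Mg, Et2O, rt; then 20, copper thiophene-2-carboxylate (3 mol%), binaphthol-derived phosphoramidite with an N,N-bis[1-(2-methoxyphenyl)ethyl]amino group (3.3 mol%), CH2Cl2, −78 °C, slow addition
Reagents that add atoms: none
Why: Copper-catalysed enantioselective allylic alkylation (SN2') of a 2-substituted cyclic allylic chloride with a Grignard reagent delivers the alkyl group to ring carbon C17, returns the double bond to the exocyclic position, and sets the (S)-centre through face selection by the chiral phosphoramidite–copper complex.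

Step 14
Reactants: 23 {4-[(1S)-2,2-dimethyl-6-methylidenecyclohexyl]but-1-yn-1-yl}trimethylsilane
Product: 24 (2S)-2-(but-3-yn-1-yl)-1,1-dimethyl-3-methylidenecyclohexane
Conditions: K2CO3, MeOH, rt
Reagents that add atoms: none
Why: Methanolysis of the alkynyl–silicon bond with carbonate (protodesilylation) frees the terminal alkyne without touching the exocyclic alkene.

Step 15
Reactants: 24 (2S)-2-(but-3-yn-1-yl)-1,1-dimethyl-3-methylidenecyclohexane
Product: 26 (2S)-2-[(3E)-4-iodo-3-methylbut-3-en-1-yl]-1,1-dimethyl-3-methylidenecyclohexane, via alkenylalane 25 (not isolated)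
Conditions: AlMe3, Cp2ZrCl2 (20 mol%), CH2Cl2, 0 °C to rt; I2, THF, −30 °C
Reagents that add atoms: trimethylaluminium, C[Al](C)C; iodine, II
Why: Zirconium-catalysed methylalumination (Negishi carboalumination) adds methyl and aluminium syn across the terminal alkyne with methyl on the internal carbon, and iodinolysis of the alkenyl–aluminium bond with retention gives the (E)-vinyl iodide, while the 1,1-disubstituted ring alkene should not react.

Step 16
Reactants: 16 (4aS,8aS)-1-ethenyl-2,5,5,8a-tetramethyl-3,4,4a,5,6,7,8,8a-octahydronaphthalene, 26 (2S)-2-[(3E)-4-iodo-3-methylbut-3-en-1-yl]-1,1-dimethyl-3-methylidenecyclohexane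
Product: 28 (4aS,8aS)-1-{(3E)-6-[(1S)-2,2-dimethyl-6-methylidenecyclohexyl]-4-methylhex-3-en-1-yl}-2,5,5,8a-tetramethyl-3,4,4a,5,6,7,8,8a-octahydronaphthalene (target CNP0271776.1), via alkylborane 27 (not isolated)
Conditions: 16, 9-BBN, THF, rt to 50 °C; then aq. Cs2CO3, 26, PdCl2(dppf), AsPh3, DMF, rt
Reagents that add atoms: none
Why: 9-BBN adds anti-Markovnikov to the terminal vinyl group of the diene only, and B-alkyl Suzuki–Miyaura coupling of the borane with the vinyl iodide forms the C12–C13 bond with retention of the (E)-geometry; the residual B–H is quenched by the aqueous base before 26 is added, so its exocyclic alkene is not hydroborated.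

Compound list
1 | 5-chloropentan-2-one | CC(=O)CCCCl | starting material
2 | 5-chloro-2-methylpentan-2-ol | CC(C)(O)CCCCl | intermediate
3 | 2-bromo-5-chloro-2-methylpentane | CC(C)(Br)CCCCl | intermediate
4 | 3-ethoxy-2-methylcyclohex-2-en-1-one | CCOC1=C(C)C(=O)CCC1 | starting material
5 | (5-chloro-2-methylpentan-2-yl)magnesium bromide | CC(C)(CCCCl)[Mg]Br | intermediate
6 | 1-(5-chloro-2-methylpentan-2-yl)-3-ethoxy-2-methylcyclohex-2-en-1-ol (as its magnesium alkoxide before the acid is added) | CCOC1=C(C)C(O)(CCC1)C(C)(C)CCCCl | intermediate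
7 | 3-(5-chloro-2-methylpentan-2-yl)-2-methylcyclohex-2-en-1-one | O=C1CCCC(C(C)(C)CCCCl)=C1C | intermediate
8 | 3-(5-iodo-2-methylpentan-2-yl)-2-methylcyclohex-2-en-1-one | O=C1CCCC(C(C)(C)CCCI)=C1C | intermediate
9 | 3-(5-iodo-2-methylpentan-2-yl)-2-methylcyclohexa-1,3-dien-1-olate (ion pair with the chiral ammonium cation) | [O-]C1=C(C)C(=CCC1)C(C)(C)CCCI | intermediate
10 | (8aS)-5,5,8a-trimethyl-3,5,6,7,8,8a-hexahydronaphthalen-1(2H)-one | O=C1CCC=C2C(C)(C)CCC[C@]12C | intermediate
11 | (4aS,8aS)-5,5,8a-trimethyloctahydronaphthalen-1(2H)-one (trans-fused) | O=C1CCC[C@H]2C(C)(C)CCC[C@]12C | intermediate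
12 | lithium (4aS,8aS)-5,5,8a-trimethyl-3,4,4a,5,6,7,8,8a-octahydronaphthalen-1-olate | [Li+].[O-]C1=CCC[C@H]2C(C)(C)CCC[C@]12C | intermediate
13 | (4aS,8aS)-2,5,5,8a-tetramethyloctahydronaphthalen-1(2H)-one (mixture of C2 epimers) | O=C1C(C)CC[C@H]2C(C)(C)CCC[C@]12C | intermediate
14 | potassium (4aS,8aS)-2,5,5,8a-tetramethyl-3,4,4a,5,6,7,8,8a-octahydronaphthalen-1-olate | [K+].[O-]C1=C(C)CC[C@H]2C(C)(C)CCC[C@]12C | intermediate
15 | (4aS,8aS)-2,5,5,8a-tetramethyl-3,4,4a,5,6,7,8,8a-octahydronaphthalen-1-yl trifluoromethanesulfonate | O=S(=O)(OC1=C(C)CC[C@H]2C(C)(C)CCC[C@]12C)C(F)(F)F | intermediate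
16 | (4aS,8aS)-1-ethenyl-2,5,5,8a-tetramethyl-3,4,4a,5,6,7,8,8a-octahydronaphthalene | C=CC1=C(C)CC[C@H]2C(C)(C)CCC[C@]12C | intermediate
17 | 2,2-dimethylcyclohexan-1-one | CC1(C)CCCCC1=O | starting material
18 | 2,2-dimethyl-6-methylidenecyclohexan-1-one | C=C1CCCC(C)(C)C1=O | intermediate
19 | 2,2-dimethyl-6-methylidenecyclohexan-1-ol (racemic) | C=C1CCCC(C)(C)C1O | intermediate
20 | 1-(chloromethyl)-3,3-dimethylcyclohex-1-ene | ClCC1=CC(C)(C)CCC1 | intermediate
21 | (4-bromobut-1-yn-1-yl)trimethylsilane | C[Si](C)(C)C#CCCBr | starting material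
22 | [4-(trimethylsilyl)but-3-yn-1-yl]magnesium bromide | C[Si](C)(C)C#CCC[Mg]Br | intermediate
23 | {4-[(1S)-2,2-dimethyl-6-methylidenecyclohexyl]but-1-yn-1-yl}trimethylsilane | C=C1CCCC(C)(C)[C@@H]1CCC#C[Si](C)(C)C | intermediate
24 | (2S)-2-(but-3-yn-1-yl)-1,1-dimethyl-3-methylidenecyclohexane | C=C1CCCC(C)(C)[C@@H]1CCC#C | intermediate
25 | {(1E)-4-[(1S)-2,2-dimethyl-6-methylidenecyclohexyl]-2-methylbut-1-en-1-yl}dimethylalane | C=C1CCCC(C)(C)[C@@H]1CC/C(C)=C/[Al](C)C | intermediate
26 | (2S)-2-[(3E)-4-iodo-3-methylbut-3-en-1-yl]-1,1-dimethyl-3-methylidenecyclohexane | C=C1CCCC(C)(C)[C@@H]1CC/C(C)=C/I | intermediate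
27 | 9-{2-[(4aS,8aS)-2,5,5,8a-tetramethyl-3,4,4a,5,6,7,8,8a-octahydronaphthalen-1-yl]ethyl}-9-borabicyclo[3.3.1]nonane | C(CB1C2CCCC1CCC2)C1=C(C)CC[C@H]2C(C)(C)CCC[C@]12C | intermediate
28 | (4aS,8aS)-1-{(3E)-6-[(1S)-2,2-dimethyl-6-methylidenecyclohexyl]-4-methylhex-3-en-1-yl}-2,5,5,8a-tetramethyl-3,4,4a,5,6,7,8,8a-octahydronaphthalene | C=C1CCCC(C)(C)[C@@H]1CC/C(C)=C/CCC1=C(C)CC[C@H]2C(C)(C)CCC[C@]12C | target

Total step count: 16. Longest linear sequence: 10 steps (steps 1–9 and 16).

Steps most likely to fail

1. Step 5 (proposed new method). The ion pair may discriminate poorly between the two faces of the dienolate, the racemic interfacial alkylation may compete, and γ-deprotonation under phase-transfer conditions may be slow. Fallback, from 8 back to 10: KOtBu in t-BuOH/THF (0 °C to rt) should give, by the same dienolate alkylation without a chiral cation, the racemic ketone rac-5,5,8a-trimethyl-3,5,6,7,8,8a-hexahydronaphthalen-1(2H)-one F1. CBS reduction of F1 (BH3·SMe2, (S)-2-methyl-CBS-oxazaborolidine) is expected to turn both enantiomers into (1R)-alcohols under reagent control, that is, into the diastereomers (1R,8aS)-5,5,8a-trimethyl-1,2,3,5,6,7,8,8a-octahydronaphthalen-1-ol F2 and (1R,8aR)-5,5,8a-trimethyl-1,2,3,5,6,7,8,8a-octahydronaphthalen-1-ol F3, which are separated by chromatography. Oxidation of F2 with Dess–Martin periodinane comes back at 10.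

2. Step 13. The copper reagent may attack the unhindered CH2 terminus (SN2 instead of SN2') because the γ-carbon is flanked by the gem-dimethyl carbon, and the enantioselectivity may erode on this hindered substrate. Fallback, from 19 back to 23: 1,3-transposition of the allylic alcohol with Ph3SiOReO3 (Et2O, 0 °C) gives (3,3-dimethylcyclohex-1-en-1-yl)methanol F4. Johnson–Claisen rearrangement (MeC(OEt)3, cat. EtCO2H, 140 °C) forms the hindered C17–C16 bond and the exocyclic alkene in racemic ethyl 2-(2,2-dimethyl-6-methylidenecyclohexyl)acetate F5. Saponification (LiOH, THF/H2O) gives racemic 2-(2,2-dimethyl-6-methylidenecyclohexyl)acetic acid F6, and resolution by chromatography on a chiral stationary phase gives 2-[(1S)-2,2-dimethyl-6-methylidenecyclohexyl]acetic acid F7. LiAlH4 gives 2-[(1S)-2,2-dimethyl-6-methylidenecyclohexyl]ethan-1-ol F8, I2/PPh3/imidazole gives (2S)-2-(2-iodoethyl)-1,1-dimethyl-3-methylidenecyclohexane F9, and lithium (trimethylsilyl)acetylide in THF/DMPU comes back at 23.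

3. Step 3. Elimination or Wurtz coupling may take over while the tertiary Grignard reagent forms, and enolisation or reduction may compete with 1,2-addition to the hindered vinylogous ester. Fallback, from 4 back to 8: prenylmagnesium chloride, which attacks through its tertiary γ-carbon (THF, −78 °C), followed by 1 M HCl gives 2-methyl-3-(2-methylbut-3-en-2-yl)cyclohex-2-en-1-one F10. Linear hydroformylation of the vinyl group (Rh(acac)(CO)2, Xantphos, CO/H2, toluene, 80 °C) gives 4-methyl-4-(2-methyl-3-oxocyclohex-1-en-1-yl)pentanal F11. NaBH4 at −78 °C reduces only the aldehyde to 3-(5-hydroxy-2-methylpentan-2-yl)-2-methylcyclohex-2-en-1-one F12, and I2/PPh3/imidazole comes back at 8.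

Further compounds
F1 | step 5 | rac-5,5,8a-trimethyl-3,5,6,7,8,8a-hexahydronaphthalen-1(2H)-one | O=C1CCC=C2C(C)(C)CCCC12C
F2 | step 5 | (1R,8aS)-5,5,8a-trimethyl-1,2,3,5,6,7,8,8a-octahydronaphthalen-1-ol | O[C@@H]1CCC=C2C(C)(C)CCC[C@]12C
F3 | step 5 | (1R,8aR)-5,5,8a-trimethyl-1,2,3,5,6,7,8,8a-octahydronaphthalen-1-ol | O[C@@H]1CCC=C2C(C)(C)CCC[C@@]12C
F4 | step 13 | (3,3-dimethylcyclohex-1-en-1-yl)methanol | OCC1=CC(C)(C)CCC1
F5 | step 13 | ethyl 2-(2,2-dimethyl-6-methylidenecyclohexyl)acetate (racemic) | CCOC(=O)CC1C(=C)CCCC1(C)C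
F6 | step 13 | 2-(2,2-dimethyl-6-methylidenecyclohexyl)acetic acid (racemic) | OC(=O)CC1C(=C)CCCC1(C)C
F7 | step 13 | 2-[(1S)-2,2-dimethyl-6-methylidenecyclohexyl]acetic acid | C=C1CCCC(C)(C)[C@@H]1CC(O)=O
F8 | step 13 | 2-[(1S)-2,2-dimethyl-6-methylidenecyclohexyl]ethan-1-ol | C=C1CCCC(C)(C)[C@@H]1CCO
F9 | step 13 | (2S)-2-(2-iodoethyl)-1,1-dimethyl-3-methylidenecyclohexane | C=C1CCCC(C)(C)[C@@H]1CCI
F10 | step 3 | 2-methyl-3-(2-methylbut-3-en-2-yl)cyclohex-2-en-1-one | C=CC(C)(C)C1=C(C)C(=O)CCC1
F11 | step 3 | 4-methyl-4-(2-methyl-3-oxocyclohex-1-en-1-yl)pentanal | O=CCCC(C)(C)C1=C(C)C(=O)CCC1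
F12 | step 3 | 3-(5-hydroxy-2-methylpentan-2-yl)-2-methylcyclohex-2-en-1-one | OCCCC(C)(C)C1=C(C)C(=O)CCC1
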